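**Plan**
1. First cut, C11–C12: an sp3–sp2 coupling joins a labdane C11 zinc reagent to the E-iodoalkene of the tetracyclic core. C4, C5, C9 and C10 are kept from abietic acid, and the C7′ formyl group travels as a vinyl group.
2. Second cut, C4′–C5′ and C9′–C10′ together. Ring A (C10′, C1′–C5′, gem-dimethyl C4′) and ring B (C8′, C9′, C10′, C5′, C7′) share the trans C5′–C10′ bond. Ring B ends on C9′, the enol carbon of the diosphenol C12′(=O)–C11′(OH)=C9′, which is the imprint of a geranyl-type cation cascade.
3. Third cut, C8′–C15 and C13′–C14: a (5+2) cycloaddition of a 2-methoxyquinone (C8′, C9′, C11′–C14′) with the vinyl end of (E)-1-iodo-2-methylbutadiene. Fourth cut, C7′–C5′: allylic vinylation of an aryl vinyl carbinol.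
4. Forward order: arene, then C7′ with the whole dienyl chain, then the quinone, then the bicyclo[3.2.1]octenedione, then rings A and B in one step, then the aldehyde, the labdane union and deprotection. The acid-labile labdane alkenes enter only after the acid step.
5. Stereochemistry: C7′ comes from the chiral iridium catalyst. C8′, C13′ and C14 come from C7′-directed facial attack and endo orientation in the (5+2) step. C5′ and C10′ come from anti addition to the E alkene steered by allylic strain at C7′. Both trisubstituted E alkenes come from syn-carboalumination.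

Key step: step 14

Numbering: unprimed atoms belong to the labdane half (C12–C15 and the C13 methyl come from the iododiene). Primed atoms belong to the abeo-abietane half.
Assumption: the (S)-configured phosphoramidite–olefin ligand is taken to give the (R) centre at C7′. If the sense of induction is the opposite, the antipodal ligand is used.

Step 1
Reactants: 1 1,2,4-trimethoxybenzene
Product: 3 2-(2,3,6-trimethoxyphenyl)propan-2-ol, via 3-lithio-1,2,4-trimethoxybenzene 2 (not isolated)
Conditions: n-BuLi, TMEDA, THF, 0 °C; acetone, −78 °C to rt; H2O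
Reagents that add atoms: acetone, CC(C)=O
Why: Directed ortho-lithiation removes the proton flanked by two methoxy groups (future C13′) and the aryllithium adds to the ketone carbonyl.

Step 2
Reactants: 3 2-(2,3,6-trimethoxyphenyl)propan-2-ol
Product: 4 1,2,4-trimethoxy-3-(propan-2-yl)benzene
Conditions: Et3SiH, CF3CO2H, CH2Cl2, 0 °C to rt
Reagents that add atoms: none
Why: Ionic hydrogenation, in which the electron-rich tertiary benzylic alcohol ionises in acid and the cation takes hydride from the silane.

Step 3
Reactants: 4 1,2,4-trimethoxy-3-(propan-2-yl)benzene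
Product: 5 1-bromo-2,4,5-trimethoxy-3-(propan-2-yl)benzene
Conditions: NBS, MeCN, 0 °C
Reagents that add atoms: N-bromosuccinimide, O=C1CCC(=O)N1Br
Why: Electrophilic aromatic bromination goes to the free position ortho and para to two methoxy groups (future C8′), because the other free position (future C9′) is activated by one methoxy group only.

Step 4
Reactants: 5 1-bromo-2,4,5-trimethoxy-3-(propan-2-yl)benzene
Product: 7 (±)-1-[2,4,5-trimethoxy-3-(propan-2-yl)phenyl]prop-2-en-1-ol, via aryllithium 6 (not isolated)
Conditions: n-BuLi, THF, −78 °C; acrolein, −78 °C; H2O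
Reagents that add atoms: acrolein, C=CC=O
Why: Bromine–lithium exchange and 1,2-addition to the enal give the branched allylic alcohol, whose racemic carbinol centre is erased in step 8.

Step 5
Reactants: 8 5-bromo-2-methylpent-2-ene
Product: 9 6-methylhept-5-en-1-yne
Conditions: lithium acetylide–ethylenediamine complex, DMSO, rt
Reagents that add atoms: lithium acetylide–ethylenediamine complex, [Li]C#C.NCCN
Why: SN2 alkylation of acetylide by an unhindered primary homoallylic bromide.

Step 6
Reactants: 9 6-methylhept-5-en-1-yne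
Product: 11 (1E)-1-iodo-2,6-dimethylhepta-1,5-diene, via alkenyldimethylalane 10 (not isolated)
Conditions: Me3Al, Cp2ZrCl2 (cat.), CH2Cl2, rt; I2, THF, −30 °C
Reagents that add atoms: trimethylaluminium, C[Al](C)C; iodine, [I][I]
Why: Negishi zirconium-catalysed carboalumination adds methyl and aluminium syn to the terminal alkyne with aluminium at the terminus, and iodinolysis with retention fixes the E geometry of the future C5′=C10′ bond.

Step 7
Reactants: 11 (1E)-1-iodo-2,6-dimethylhepta-1,5-diene
Product: 14 potassium [(1E)-2,6-dimethylhepta-1,5-dien-1-yl]trifluoroborate, via alkenyllithium 12 (not isolated), via lithium alkenyltrimethoxyborate 13 (not isolated)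
Conditions: t-BuLi (2 equiv), Et2O, −78 °C; B(OMe)3, −78 °C to rt; KHF2, MeOH–H2O
Reagents that add atoms: trimethyl borate, COB(OC)OC; potassium hydrogen difluoride, [K+].F.[F-]
Why: Iodine–lithium exchange, borylation and fluoride exchange all proceed with retention at the alkenyl carbon and give a bench-stable trifluoroborate.

Step 8
Reactants: 7 (±)-1-[2,4,5-trimethoxy-3-(propan-2-yl)phenyl]prop-2-en-1-ol; 14 potassium [(1E)-2,6-dimethylhepta-1,5-dien-1-yl]trifluoroborate
Product: 15 1-[(3R,4E)-5,9-dimethyldeca-1,4,8-trien-3-yl]-2,4,5-trimethoxy-3-(propan-2-yl)benzene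
Conditions: [Ir(cod)Cl]2 (cat.), (S)-BINOL-derived dibenzazepinyl phosphoramidite–olefin ligand, n-Bu4NHSO4, KHF2, 1,4-dioxane, rt
Reagents that add atoms: none
Why: Iridium-catalysed enantioconvergent allylic vinylation of a branched aryl vinyl carbinol, in which the chiral allyl-iridium species is attacked at its benzylic terminus so that the ligand sets C7′ as R, while ipso substitution at boron (through a tertiary β-boryl cation) keeps the E alkene.

Step 9
Reactants: 15 1-[(3R,4E)-5,9-dimethyldeca-1,4,8-trien-3-yl]-2,4,5-trimethoxy-3-(propan-2-yl)benzene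
Product: 16 5-[(3R,4E)-5,9-dimethyldeca-1,4,8-trien-3-yl]-2-methoxy-3-(propan-2-yl)cyclohexa-2,5-diene-1,4-dione
Conditions: (NH4)2Ce(NO3)6, MeCN–H2O, 0 °C, used at once
Reagents that add atoms: water, O
Why: Oxidative demethylation of the para-dimethoxy pair (C11′ and C14′) is fast at 0 °C, leaves the C12′ methoxy group and tolerates isolated alkenes as in prenylated quinone syntheses, and C7′ is not touched under these non-basic conditions.

Step 10
Reactants: 17 prop-2-yn-1-ol
Product: 19 (2E)-3-iodo-2-methylprop-2-en-1-ol, via alkoxide-bound alkenylalane 18 (not isolated)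
Conditions: Me3Al (3 equiv), Cp2ZrCl2 (cat.), CH2Cl2, 0 °C to rt; I2, THF, −30 °C; H2O
Reagents that add atoms: trimethylaluminium, C[Al](C)C; iodine, [I][I]
Why: Negishi carboalumination of the aluminium alkoxide followed by iodinolysis gives the E-iodoalkene that becomes C12=C13 with its methyl group.

Step 11
Reactants: 19 (2E)-3-iodo-2-methylprop-2-en-1-ol
Product: 20 (2E)-3-iodo-2-methylprop-2-enal
Conditions: MnO2, CH2Cl2, rt
Reagents that add atoms: none
Why: Allylic alcohol oxidation on manganese dioxide is neutral and does not isomerise the iodoalkene.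

Step 12
Reactants: 20 (2E)-3-iodo-2-methylprop-2-enal
Product: 21 (1E)-1-iodo-2-methylbuta-1,3-diene
Conditions: MePPh3Br, NaHMDS, THF, 0 °C; then 20, −78 °C to 0 °C; kept as a solution
Reagents that add atoms: methyltriphenylphosphonium bromide, C[P+](c1ccccc1)(c1ccccc1)c1ccccc1.[Br-]
Why: Wittig methylenation of the enal installs the C14=C15 vinyl group and leaves the E-iodoalkene unchanged.

Step 13
Reactants: 16 5-[(3R,4E)-5,9-dimethyldeca-1,4,8-trien-3-yl]-2-methoxy-3-(propan-2-yl)cyclohexa-2,5-diene-1,4-dione; 21 (1E)-1-iodo-2-methylbuta-1,3-diene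
Product: 22 bicyclic diosphenol 3-hydroxy-7-endo-[(1E)-1-iodoprop-1-en-2-yl]-1-(propan-2-yl)-5-[(3R,4E)-5,9-dimethyldeca-1,4,8-trien-3-yl]bicyclo[3.2.1]oct-3-ene-2,8-dione (C8′ C13′ C14 as in the target)
Conditions: TiCl4, 2,6-di-tert-butyl-4-methylpyridine, 21 (excess), CH2Cl2, −78 to −40 °C; H2O
Reagents that add atoms: none
Why: Lewis-acid-promoted (5+2) cycloaddition of a 2-alkoxy-1,4-benzoquinone with a conjugated alkene (perezone–pipitzol type, known intermolecularly for styrenes and in tethered form for 1,3-dienes): TiCl4 chelated by O11′ and the C12′ methoxy group makes C8′ electrophilic, the unsubstituted terminus C15 adds there, the transoid iodoallyl cation is closed at C14 by C13′ and chloride removes the methyl group under aprotic conditions that spare the polyene, while C8′, C13′ and C14 are set by approach anti to the C5′=C10′ arm that folds under one quinone face when H7′ eclipses the C14′ carbonyl side and by the endo, charge-stacked placement of the iodoalkenyl group.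

Step 14
Reactants: 22 bicyclic diosphenol with the acyclic dienyl chain on C7′
Product: 23 tetracyclic diosphenol with rings A and B closed (H5′ and the C10′ methyl trans; C7′ vinyl trans to C4′; E-iodoalkenyl on C14)
Conditions: SnCl4, 2-methoxyphenol, CH2Cl2–toluene, −78 °C; H2O
Reagents that add atoms: none
Why: The SnCl4-bound phenol acts as a Lewis-acid-assisted Brønsted acid and protonates C3′ of the terminal C3′=C4′ alkene; the tertiary C4′ cation is attacked by C5′ of the E-C5′=C10′ alkene, the developing C10′ cation is trapped by C9′, the enol carbon of the tin-chelated diosphenol C12′(=O)–C11′(OH)=C9′, and loss of H9′ restores the diosphenol, so that C4′–C5′ and C9′–C10′ form in one operation. The closest known reaction type is the proton-initiated cation–olefin bicyclisation of geranyl-type chains that ends on an arene, a β-keto ester enol or a silyl enol ether, including closures to trans-fused 6-5-6 hexahydrofluorenes. Ring A closes 6-endo-trig through a chair and ring B closes 5-exo-trig with respect to the C9′=C11′ enol bond (5-enolexo), the polarity of the enol directing the attack to C9′. C5′ and C10′ result from anti addition across the E alkene, which places H5′ and the C10′ methyl group trans, and their sense relative to the bicycle is dictated by C7′: allylic 1,3-strain with the C10′ methyl group holds H7′ in the alkene plane, C8′ with C9′ therefore sits on one alkene face and C4′ must add to the other. The step needs initiation at C3′=C4′ only and carbon capture instead of proton loss: the monosubstituted vinyl group and the iodine-deactivated C12=C13 alkene are far less basic, C5′=C10′ is shielded by the neopentylic C7′–C8′ surroundings, neither ketone can enolise, and alkenes formed by premature proton loss from C10′ re-enter the cation manifold under the acid.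

Step 15
Reactants: 23 tetracyclic diosphenol
Product: 24 C11′ tert-butyldimethylsilyl ether of 23
Conditions: TBSOTf, 2,6-lutidine, CH2Cl2, 0 °C
Reagents that add atoms: tert-butyldimethylsilyl triflate, CC(C)(C)[Si](C)(C)OS(=O)(=O)C(F)(F)F
Why: O-silylation of the acidic enol masks a group that periodate would cleave and that would protonate the zinc reagent, and no other enolisable site exists in the molecule.

Step 16
Reactants: 24 C11′ tert-butyldimethylsilyl ether of 23
Product: 26 C7′ aldehyde of the silylated tetracycle, via vicinal diol 25 (not isolated)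
Conditions: OsO4 (cat.), NaIO4, 2,6-lutidine, 1,4-dioxane–H2O, rt
Reagents that add atoms: osmium tetroxide, O=[Os](=O)(=O)=O; sodium periodate (renews the osmium-bound oxygen), [Na+].[O-]I(=O)(=O)=O
Why: Lemieux–Johnson cleavage, in which OsO4 takes the only electronically normal and accessible alkene (the monosubstituted C7′ vinyl group) while the iodoalkene is deactivated and the silyloxy-enone is tetrasubstituted, and periodate then releases the formyl group with C7′ unchanged.

Step 17
Reactants: 27 abietic acid
Product: 28 2-(trimethylsilyl)ethyl abietate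
Conditions: 2-(trimethylsilyl)ethanol, PPh3, DIAD, THF, 0 °C to rt
Reagents that add atoms: 2-(trimethylsilyl)ethanol, C[Si](C)(C)CCO
Why: Mitsunobu esterification lets the hindered C4 carboxylate act as the nucleophile toward an activated primary alcohol and installs an ester that fluoride removes at the end.

Step 18
Reactants: 28 2-(trimethylsilyl)ethyl abietate
Product: 30 2-(trimethylsilyl)ethyl 13-oxo-13,14-secoabiet-7-en-14-al-18-oate, via 13,14-diol 29 (not isolated)
Conditions: OsO4 (cat.), NMO, acetone–H2O, rt; NaIO4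
Reagents that add atoms: osmium tetroxide, O=[Os](=O)(=O)=O; N-methylmorpholine N-oxide, C[N+]1([O-])CCOCC1
Why: Dihydroxylation of abietates is known to take the C13=C14 bond of the heteroannular diene, and periodate cleavage of the diol opens ring C to an isopropyl ketone (C13) and a C7=C8 enal whose carbonyl carbon becomes C17, with C9 untouched.

Step 19
Reactants: 30 2-(trimethylsilyl)ethyl 13-oxo-13,14-secoabiet-7-en-14-al-18-oate
Product: 31 2-(trimethylsilyl)ethyl 14-hydroxy-13-oxo-13,14-secoabiet-7-en-18-oate
Conditions: NaBH4, CH2Cl2–MeOH, −78 °C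
Reagents that add atoms: none
Why: Low-temperature borohydride reduction is chemoselective for the aldehyde (1,2-mode) over the hindered isopropyl ketone and the neopentylic ester.

Step 20
Reactants: 31 2-(trimethylsilyl)ethyl 14-hydroxy-13-oxo-13,14-secoabiet-7-en-18-oate
Product: 34 2-(trimethylsilyl)ethyl 13-oxo-13,14-secoabiet-8(14)-en-18-oate (exocyclic C8=C17 methylene), via N-allyl sulfonylhydrazine 32 (not isolated), via allylic diazene 33 (not isolated)
Conditions: 2-nitrobenzenesulfonylhydrazide, PPh3, DEAD, N-methylmorpholine, −30 °C to rt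
Reagents that add atoms: none
Why: Myers reductive allylic transposition, in which Mitsunobu displacement at the primary allylic carbon and loss of sulfinate give a monoalkyl diazene whose retro-ene loss of nitrogen delivers hydrogen to C7 and moves the alkene to the exocyclic position without creating a stereocentre.

Step 21
Reactants: 34 2-(trimethylsilyl)ethyl 13-oxo-13,14-secoabiet-8(14)-en-18-oate
Product: 36 12-hydroxy derivative of 34 (C12 epimers), via potassium enolate 35 (not isolated)
Conditions: KHMDS, THF, −78 °C; 2-(phenylsulfonyl)-3-phenyloxaziridine, −78 °C; H2O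
Reagents that add atoms: 2-(phenylsulfonyl)-3-phenyloxaziridine, O=S(=O)(c1ccccc1)N1OC1c1ccccc1
Why: Kinetic deprotonation occurs at the C12 methylene, not at the isopropyl methine, and Davis oxidation of the enolate gives the acyloin, whose new carbinol centre is destroyed in the next step.

Step 22
Reactants: 36 12-hydroxy derivative of 34
Product: 37 2-(trimethylsilyl)ethyl 12-oxo-13,14,15,16-tetranorlabd-8(17)-en-18-oate (C12 aldehyde)
Conditions: Pb(OAc)4, MeOH–CH2Cl2, 0 °C
Reagents that add atoms: none
Why: Criegee-type cleavage of the α-hydroxy ketone breaks C12–C13 to give the aldehyde and methyl isobutyrate under conditions that leave the 1,1-disubstituted alkene alone.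

Step 23
Reactants: 37 C12 aldehyde
Product: 38 18-[2-(trimethylsilyl)ethyl] hydrogen 13,14,15,16-tetranorlabd-8(17)-ene-12,18-dioate (C12 acid)
Conditions: NaClO2, NaH2PO4, 2-methylbut-2-ene, t-BuOH–H2O, rt
Reagents that add atoms: sodium chlorite, [Na+].[O-]Cl=O
Why: Pinnick oxidation with an alkene scavenger for hypochlorous acid converts the aldehyde into the acid without touching C8=C17 or C9.

Step 24
Reactants: 38 C12 acid
Product: 40 2-(trimethylsilyl)ethyl 11-iodo-12,13,14,15,16-pentanorlabd-8(17)-en-18-oate, via thiohydroxamate ester 39 (not isolated)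
Conditions: N-hydroxypyridine-2-thione, DCC, CH2Cl2, dark, 0 °C; CHI3, hν (tungsten lamp), rt
Reagents that add atoms: iodoform, C(I)(I)I
Why: Barton decarboxylative iodination, in which the primary C11 radical is trapped by fast iodine-atom transfer before homoallyl–cyclopropylcarbinyl rearrangement, and the absence of electrophilic iodine avoids iodolactonisation of the γ,δ-unsaturated acid.

Step 25
Reactants: 40 2-(trimethylsilyl)ethyl 11-iodo-12,13,14,15,16-pentanorlabd-8(17)-en-18-oate; 26 C7′ aldehyde of the silylated tetracycle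
Product: 42 doubly silyl-protected target (C11′ silyl ether and C4 trimethylsilylethyl ester), via alkylzinc iodide 41 (not isolated)
Conditions: Zn dust, LiCl, THF, 40 °C; then 26, Pd(dppf)Cl2 (cat.), THF, rt
Reagents that add atoms: none
Why: Negishi sp3–sp2 coupling, in which zinc inserts into the primary carbon–iodine bond without harming the ester, the alkylzinc iodide ignores aldehyde and ketones, the alkenyl iodide couples with retention so that C12=C13 stays E, and the wide-bite-angle ligand favours reductive elimination over β-hydride loss toward C9.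

Step 26
Reactants: 42 doubly silyl-protected target
Product: 43 CNP0256710.1
Conditions: TASF, DMF, 0 °C to rt; aq NaH2PO4
Reagents that add atoms: none
Why: Fluoride removes the enol silyl ether and fragments the 2-(trimethylsilyl)ethyl ester under non-hydrolytic conditions that spare the non-enolisable 1,3-diketone and both labdane alkenes, and C7′ already carries the formyl group trans to C4′, which should be the more stable arrangement.

**Compound list**
1 | 1,2,4-trimethoxybenzene | COc1ccc(OC)c(OC)c1 | starting material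
2 | 3-lithio-1,2,4-trimethoxybenzene | COc1ccc(OC)c([Li])c1OC | intermediate
3 | 2-(2,3,6-trimethoxyphenyl)propan-2-ol | COc1ccc(OC)c(C(C)(C)O)c1OC | intermediate
4 | 1,2,4-trimethoxy-3-(propan-2-yl)benzene | COc1ccc(OC)c(C(C)C)c1OC | intermediate
5 | 1-bromo-2,4,5-trimethoxy-3-(propan-2-yl)benzene | COc1cc(Br)c(OC)c(C(C)C)c1OC | intermediate
6 | 2,4,5-trimethoxy-3-(propan-2-yl)phenyllithium | COc1cc([Li])c(OC)c(C(C)C)c1OC | intermediate
7 | (±)-1-[2,4,5-trimethoxy-3-(propan-2-yl)phenyl]prop-2-en-1-ol | C=CC(O)c1cc(OC)c(OC)c(C(C)C)c1OC | intermediate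
8 | 5-bromo-2-methylpent-2-ene | CC(C)=CCCBr | starting material
9 | 6-methylhept-5-en-1-yne | C#CCCC=C(C)C | intermediate
10 | [(1E)-2,6-dimethylhepta-1,5-dien-1-yl]dimethylalane | C[Al](C)/C=C(\C)CCC=C(C)C | intermediate
11 | (1E)-1-iodo-2,6-dimethylhepta-1,5-diene | I/C=C(\C)CCC=C(C)C | intermediate
12 | (1E)-2,6-dimethylhepta-1,5-dien-1-yllithium | [Li]/C=C(\C)CCC=C(C)C | intermediate
13 | lithium [(1E)-2,6-dimethylhepta-1,5-dien-1-yl]trimethoxyborate | [Li+].CO[B-](OC)(OC)/C=C(\C)CCC=C(C)C | intermediate
14 | potassium [(1E)-2,6-dimethylhepta-1,5-dien-1-yl]trifluoroborate | [K+].F[B-](F)(F)/C=C(\C)CCC=C(C)C | intermediate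
15 | 1-[(3R,4E)-5,9-dimethyldeca-1,4,8-trien-3-yl]-2,4,5-trimethoxy-3-(propan-2-yl)benzene | COc1cc([C@H](C=C)/C=C(\C)CCC=C(C)C)c(OC)c(C(C)C)c1OC | intermediate
16 | 5-[(3R,4E)-5,9-dimethyldeca-1,4,8-trien-3-yl]-2-methoxy-3-(propan-2-yl)cyclohexa-2,5-diene-1,4-dione | COC1=C(C(C)C)C(=O)C([C@H](C=C)/C=C(\C)CCC=C(C)C)=CC1=O | intermediate
17 | prop-2-yn-1-ol | C#CCO | starting material
18 | dimethylaluminium alkoxide of (2E)-3-(dimethylalumanyl)-2-methylprop-2-en-1-ol | C[Al](C)OC/C(C)=C/[Al](C)C | intermediate
19 | (2E)-3-iodo-2-methylprop-2-en-1-ol | I/C=C(\C)CO | intermediate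
20 | (2E)-3-iodo-2-methylprop-2-enal | I/C=C(\C)C=O | intermediate
21 | (1E)-1-iodo-2-methylbuta-1,3-diene | I/C=C(\C)C=C | intermediate
22 | key-step precursor: 3-hydroxy-7-endo-[(1E)-1-iodoprop-1-en-2-yl]-1-(propan-2-yl)-5-[(3R,4E)-5,9-dimethyldeca-1,4,8-trien-3-yl]bicyclo[3.2.1]oct-3-ene-2,8-dione (C1 = C13′, C5 = C8′, C7 = C14, configured as in the target) | I/C=C(\C)[C@@H]1C[C@]2(C(=O)[C@]1(C(C)C)C(=O)C(O)=C2)[C@H](C=C)/C=C(\C)CCC=C(C)C | intermediate
23 | key-step product: tetracyclic diosphenol, rings A and B trans-fused (H5′ anti to the C10′ methyl), C7′ vinyl trans to C4′, E-iodoalkenyl on C14 | I/C=C(\C)[C@@H]1C[C@@]23C(=O)[C@]1(C(C)C)C(=O)C(O)=C2[C@@]1(C)CCCC(C)(C)[C@@H]1[C@H]3C=C | intermediate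
24 | C11′ tert-butyldimethylsilyl ether of 23 | I/C=C(\C)[C@@H]1C[C@@]23C(=O)[C@]1(C(C)C)C(=O)C(O[Si](C)(C)C(C)(C)C)=C2[C@@]1(C)CCCC(C)(C)[C@@H]1[C@H]3C=C | intermediate
25 | 1,2-diol from the C7′ vinyl group of 24 (carbinol epimers) | I/C=C(\C)[C@@H]1C[C@@]23C(=O)[C@]1(C(C)C)C(=O)C(O[Si](C)(C)C(C)(C)C)=C2[C@@]1(C)CCCC(C)(C)[C@@H]1[C@H]3C(O)CO | intermediate
26 | C7′ aldehyde of the silylated tetracycle | I/C=C(\C)[C@@H]1C[C@@]23C(=O)[C@]1(C(C)C)C(=O)C(O[Si](C)(C)C(C)(C)C)=C2[C@@]1(C)CCCC(C)(C)[C@@H]1[C@H]3C=O | intermediate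
27 | abietic acid | CC(C)C1=CC2=CC[C@@H]3[C@](C)(CCC[C@@]3(C)C(=O)O)[C@H]2CC1 | starting material
28 | 2-(trimethylsilyl)ethyl abietate | CC(C)C1=CC2=CC[C@@H]3[C@](C)(CCC[C@@]3(C)C(=O)OCC[Si](C)(C)C)[C@H]2CC1 | intermediate
29 | 2-(trimethylsilyl)ethyl 13,14-dihydroxyabiet-7-en-18-oate (cis-diol, C13 and C14 inconsequential) | CC(C)C1(O)C(O)C2=CC[C@@H]3[C@](C)(CCC[C@@]3(C)C(=O)OCC[Si](C)(C)C)[C@H]2CC1 | intermediate
30 | 2-(trimethylsilyl)ethyl 13-oxo-13,14-secoabiet-7-en-14-al-18-oate | O=CC1=CC[C@@H]2[C@](C)(CCC[C@@]2(C)C(=O)OCC[Si](C)(C)C)[C@H]1CCC(=O)C(C)C | intermediate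
31 | 2-(trimethylsilyl)ethyl 14-hydroxy-13-oxo-13,14-secoabiet-7-en-18-oate | OCC1=CC[C@@H]2[C@](C)(CCC[C@@]2(C)C(=O)OCC[Si](C)(C)C)[C@H]1CCC(=O)C(C)C | intermediate
32 | N-allyl-N-(2-nitrobenzenesulfonyl)hydrazine from 31 | NN(CC1=CC[C@@H]2[C@](C)(CCC[C@@]2(C)C(=O)OCC[Si](C)(C)C)[C@H]1CCC(=O)C(C)C)S(=O)(=O)c1ccccc1[N+](=O)[O-] | intermediate
33 | allylic monoalkyl diazene from 32 | N=NCC1=CC[C@@H]2[C@](C)(CCC[C@@]2(C)C(=O)OCC[Si](C)(C)C)[C@H]1CCC(=O)C(C)C | intermediate
34 | 2-(trimethylsilyl)ethyl 13-oxo-13,14-secoabiet-8(14)-en-18-oate | C=C1CC[C@@H]2[C@](C)(CCC[C@@]2(C)C(=O)OCC[Si](C)(C)C)[C@H]1CCC(=O)C(C)C | intermediate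
35 | potassium C12=C13 enolate of 34 | C=C1CC[C@@H]2[C@](C)(CCC[C@@]2(C)C(=O)OCC[Si](C)(C)C)[C@H]1CC=C([O-])C(C)C.[K+] | intermediate
36 | 12-hydroxy derivative of 34 (C12 epimers) | C=C1CC[C@@H]2[C@](C)(CCC[C@@]2(C)C(=O)OCC[Si](C)(C)C)[C@H]1CC(O)C(=O)C(C)C | intermediate
37 | 2-(trimethylsilyl)ethyl 12-oxo-13,14,15,16-tetranorlabd-8(17)-en-18-oate | C=C1CC[C@@H]2[C@](C)(CCC[C@@]2(C)C(=O)OCC[Si](C)(C)C)[C@H]1CC=O | intermediate
38 | 18-[2-(trimethylsilyl)ethyl] hydrogen 13,14,15,16-tetranorlabd-8(17)-ene-12,18-dioate | C=C1CC[C@@H]2[C@](C)(CCC[C@@]2(C)C(=O)OCC[Si](C)(C)C)[C@H]1CC(=O)O | intermediate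
39 | 2-thioxopyridin-1-yl ester of 38 | C=C1CC[C@@H]2[C@](C)(CCC[C@@]2(C)C(=O)OCC[Si](C)(C)C)[C@H]1CC(=O)On1ccccc1=S | intermediate
40 | 2-(trimethylsilyl)ethyl 11-iodo-12,13,14,15,16-pentanorlabd-8(17)-en-18-oate | C=C1CC[C@@H]2[C@](C)(CCC[C@@]2(C)C(=O)OCC[Si](C)(C)C)[C@H]1CI | intermediate
41 | C11 alkylzinc iodide from 40 | C=C1CC[C@@H]2[C@](C)(CCC[C@@]2(C)C(=O)OCC[Si](C)(C)C)[C@H]1C[Zn]I | intermediate
42 | doubly silyl-protected target | C=C1CC[C@@H]2[C@](C)(CCC[C@@]2(C)C(=O)OCC[Si](C)(C)C)[C@H]1C/C=C(\C)[C@@H]1C[C@@]23C(=O)[C@]1(C(C)C)C(=O)C(O[Si](C)(C)C(C)(C)C)=C2[C@@]1(C)CCCC(C)(C)[C@@H]1[C@H]3C=O | intermediate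
43 | CNP0256710.1 | C=C1CC[C@@H]2[C@](C)(CCC[C@@]2(C)C(=O)O)[C@H]1C/C=C(\C)[C@@H]1C[C@@]23C(=O)[C@]1(C(C)C)C(=O)C(O)=C2[C@@]1(C)CCCC(C)(C)[C@@H]1[C@H]3C=O | target

**Totals**
Total step count: 26.
Longest linear sequence: 12 steps (steps 1–4, 8, 9, 13–16, 25, 26).

**Steps most likely to fail**

1. Step 13. Attack of the diene on the fully substituted C8′ may be too slow. Faster alternatives are closure of the first-formed zwitterion onto C9′ (a Diels–Alder-type or (2+2) outcome), addition at the unsubstituted C9′, and acid-induced tautomerisation of the quinone to a quinone methide. Discrimination between the two quinone faces by C7′ may also be weak.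
 The fallback sets out from 15 and comes back at 23.
 - Anodic oxidation of 15 (Pt anode, KOH, MeOH, 0 °C) would give the quinone bisketal F1.
 - Mild aqueous acid removes the C14′ ketal, whose ionisation is assisted vinylogously by the C12′ methoxy group. This leaves the C11′ dimethyl monoketal F2.
 - TMSOTf ionises F2 to a discrete methoxy-substituted pentadienyl cation, a much stronger electrophile than the titanium-bound quinone. It should take up 21 in the cationic quinone-monoketal (5+2) mode to give the C11′ methyl enol ether of the bicycle F3.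
 - F3 is cyclised under the conditions of step 14, with the enol ether as terminator, to the tetracyclic methyl enol ether F4.
 - BBr3 at low temperature frees the diosphenol 23.

2. Step 14. The cascade may become stepwise. Proton loss from the C10′ cation would give monocyclic dienes, and their re-protonation and axial capture would erode the trans ring fusion toward the cis-hydrindane. Early protonation of C5′=C10′ would close ring B without ring A, and the cross-conjugated enol may capture the cation too slowly.
 The fallback sets out from 15 and comes back at 23. It forms the same two bonds one stage earlier, with the aromatic C9′ as terminator.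
 - The same acid applied to 15 would give the trans-fused hexahydrofluorene F5 in the well-known arene-terminated mode, under the same allylic-strain control by C7′.
 - (NH4)2Ce(NO3)6 converts F5 into the tricyclic methoxyquinone F6.
 - The TiCl4-promoted (5+2) cycloaddition of F6 with 21, on the face opposite the axial C10′ methyl group, delivers 23.

3. Step 25. Zinc insertion into the β-branched iodide may stall. The C11–palladium intermediate may lose the allylic β-hydrogen at C9. The zinc reagent may also be consumed by protonation or homocoupling before it meets the hindered core.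
 The fallback sets out from 38 and comes back at 42.
 - The acid is condensed with N-hydroxyphthalimide (DIC, DMAP) to the redox-active ester F7.
 - F7 is joined to 26 by nickel-catalysed reductive decarboxylative cross-electrophile coupling (NiBr2(dme), 4,4′-di-tert-butyl-2,2′-bipyridine, Zn, DMA). This is a radical route that needs no preformed organometal and tolerates the carbonyl groups.

**Further compounds**
F1 | step 13 | C11′,C14′-bis(dimethyl ketal) of quinone 16 | COC1=C(C(C)C)C(OC)(OC)C([C@H](C=C)/C=C(\C)CCC=C(C)C)=CC1(OC)OC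
F2 | step 13 | C11′ dimethyl monoketal of quinone 16 | COC1=C(C(C)C)C(=O)C([C@H](C=C)/C=C(\C)CCC=C(C)C)=CC1(OC)OC
F3 | step 13 | C11′ methyl enol ether of 22 | I/C=C(\C)[C@@H]1C[C@]2(C(=O)[C@]1(C(C)C)C(=O)C(OC)=C2)[C@H](C=C)/C=C(\C)CCC=C(C)C
F4 | step 13 | C11′ methyl enol ether of 23 | I/C=C(\C)[C@@H]1C[C@@]23C(=O)[C@]1(C(C)C)C(=O)C(OC)=C2[C@@]1(C)CCCC(C)(C)[C@@H]1[C@H]3C=C
F5 | step 14 | trans-fused hexahydrofluorene (tricyclic trimethoxyarene with C7′ vinyl) | COc1c(OC)c(C(C)C)c(OC)c2c1[C@@]1(C)CCCC(C)(C)[C@@H]1[C@H]2C=C
F6 | step 14 | tricyclic 12′-methoxy-11′,14′-quinone with C7′ vinyl | COC1=C(C(C)C)C(=O)C2=C(C1=O)[C@@]1(C)CCCC(C)(C)[C@@H]1[C@H]2C=C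
F7 | step 25 | N-hydroxyphthalimide ester of acid 38 | C=C1CC[C@@H]2[C@](C)(CCC[C@@]2(C)C(=O)OCC[Si](C)(C)C)[C@H]1CC(=O)ON1C(=O)c2ccccc2C1=O
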